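The data come from a simulation with made-up constants; noise was put on by code.

The pitfall with this flask is to follow Z, whose readings up to 3.00 h carry a scatter of 2 percentage points and could pass for a straight fall, when the candidate steps, Q + G to X + J and Z + X to E + Q, tell you to follow G.

| setting | teal | blue | violet | north | east | south-east |
|---|---|---|---|---|---|---|
| Z | 0.050 M | 0.050 M | 0.050 M | 0.050 M | 0.050 M | 0.050 M |
| G | 0.060 M | 0.060 M | 0.030 M | 0.0600 M | 0.0600 M | 0.0600 M |
| Q | 2.5 mM | 3.8 mM | 5 mM | 5.0 mM | 5.0 mM | 5.0 mM |
| remark | run made earlier | run made earlier | run made earlier |  |  |  |
| time |  |  |  | 4.0 h | 5.0 h | 6.0 h |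
| volume of the second phase over the first |  |  |  | 1.0 | 1.0 | 1.0 |

- teal (time / h: Z / %, E / %): 0.200: 103, 1; 0.667: 96, 3; 1.00: 95, 6; 2.00: 85, 10; 2.50: 87, 12; 3.00: 88, 10
- blue (time / h: Z / %, E / %): 0.200: 100, 0; 0.667: 94, 10; 1.00: 93, 8; 2.00: 90, 15; 2.50: 85, 13; 3.00: 83, 20
- violet (time / h: Z / %, E / %): 0.250: 101, 1; 0.833: 100, 6; 1.33: 95, 7; 2.50: 90, 12; 3.00: 89, 12

(standard deviation of a reading: 2 percentage points)

- which of these there is most of at the end, counted by the Z in it, north (Z / E)
- which of these there is most of at the end, counted by the Z in it, east (Z / E)
- which of these there is most of at the end, counted by the Z in it, south-east (Z / E)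
- amount of the one of these that there is most of at the end, in percent of the Z charged, north
- amount of the one of these that there is most of at the end, in percent of the Z charged, east
- amount of the one of these that there is most of at the end, in percent of the Z charged, south-east

- in the second phase: G, J; everything else is in the first
- charges count per volume of the first phase; a concentration in a rate is the amount of a species over the volume of its own phase; every rate counts per litre of the first phase
- candidate steps: Q + G <-> X + J; Z + X <-> E + Q
- the earlier runs hold the two phases in the same ratio of volumes as the flask asked about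

Violet holds twice the Q of teal and half its G, and at 3.00 h they show 12% and 10% of E against a scatter of 2 points, so I take the pace as proportional to cQ·cG, with cQ as charged. Divide the rate at which Z is lost by the rate at which G is lost and time drops out: each Z turned has cost one G, so cG falls as cZ falls, provided little of the catalyst stands as X. Pooling the last readings of teal, blue and violet, with the mean of Z lost and E gained as the G spent, I get 14.1 /M/h for the turnover constant κ, the logarithm of cG at the start over cG now, divided by cQ·t. From κ I reckon Z left at 70.6% in north, 64.5% in east and 58.7% in south-east. The forecast also names Z, Z and Z, but at a higher 73%, 68% and 63%, “Allowing for some slowing from J build-up, reversibility or Z depletion”.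

What stands most is Z in north at 69.5%, Z in east at 63.5% and Z in south-east at 58.0%, which puts the forecast 5 points high in south-east.

    Q + G ⇌ X + J (K = 1.75, k = 0.258 /M/min)
    Z + X ⇌ E + Q (K = 9.65, k = 30.8 /M/min)

In south-east at 6.00 h, X has a forward half-life of 0.78 min, far shorter than the 0.75 h of Q by its forward step with G at the charges of north. South-east holds 92.1% of its catalyst as Q, the resting state, and 7.89% as X, and on these two half-lives Q + G is the rate-limiting step. The G left in south-east, 64.3% of its charge, reads κ as 14.7 /M/h. Take south-east with 0.0085 M of Q instead: κ gives G left at 48.8% and Z left at 38.6%, so E leads. That flask computes to G 48.9%, Z 41.0% and E 59.0%.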